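**Plan** (target numbered O-1, C-2 to C-5; aryl groups on C-2 and C-5, CH2OH groups on C-3 and C-4)

- Retrosynthesis: the phenols and primary alcohols are unmasked last. The C-3–C-4 ring bond is cut by reversing a Wolff ring contraction, so the C-3 hydroxymethyl carbon returns as the carbonyl of a 2,6-diaryltetrahydropyran-4-one. The C-5–aryl and C-4–CH2OH bonds are then cut together (conjugate addition with enolate trapping). The remaining dihydropyranone is cut into benzylated syringaldehyde and a siloxydiene.
- Forward: the six-membered oxygen ring is made first by hetero-Diels–Alder reaction. The second aryl group and the hydroxymethyl group are then attached with no ring formed. The pyranone is contracted to the tetrahydrofuran, reduced and deprotected.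
- Stereochemistry: C-2 comes from the BINOL titanium catalyst, C-5 from axial attack anti to the C-2 aryl group, C-4 from enolate trapping anti to the new aryl group, and C-3 from equilibration of the ester to the all-trans isomer.
- Enabling feature: the aryl groups on C-2 and C-5 are trans across O-1 of the tetrahydrofuran ring, which is what axial conjugate addition to a 2-aryl-2,3-dihydro-4H-pyran-4-one delivers. The CH2OH carbon on C-3 can be the extruded carbonyl carbon of that six-membered ring.

Key step: step 5

Assumption: (R)-BINOL with Ti(OiPr)4 is taken to expose the Re face of the benzylated aldehyde, as it does in additions to other aryl aldehydes, which gives the (R)-dihydropyranone; if the configuration proves opposite, (S)-BINOL is used.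

**Route**

Step 1
Reactants: 1 syringaldehyde (4-hydroxy-3,5-dimethoxybenzaldehyde); 2 benzyl bromide
Product: 3 4-benzyloxy-3,5-dimethoxybenzaldehyde
Conditions: K2CO3, DMF, 60 °C
Reagents that add atoms: none
Why: Williamson ether synthesis on the acidic phenol masks it for the organometallic and hydride steps and leaves a group removable by hydrogenolysis at the end.

Step 2
Reactants: 3 4-benzyloxy-3,5-dimethoxybenzaldehyde; 4 (E)-1-methoxy-3-(trimethylsilyloxy)buta-1,3-diene
Product: 6 (R)-2-(4-benzyloxy-3,5-dimethoxyphenyl)-2,3-dihydro-4H-pyran-4-one, via silyl aldol adduct 5 (not isolated)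
Conditions: (R)-BINOL (20 mol %), Ti(OiPr)4 (20 mol %), 4 Å MS, Et2O, −20 °C; then CF3CO2H, CH2Cl2, 0 °C
Reagents that add atoms: none
Why: Enantioselective hetero-Diels–Alder reaction in its stepwise Mukaiyama aldol/cyclisation form, in which the BINOL titanium complex shields one face of the bound aldehyde so that the carbinol centre (later C-2 of the target) is set by the catalyst, and acid then closes the ring by oxa-Michael addition with loss of methanol.

Step 3
Reactants: 7 4-bromo-2,6-dimethoxyphenol; 2 benzyl bromide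
Product: 8 2-benzyloxy-5-bromo-1,3-dimethoxybenzene
Conditions: K2CO3, DMF, 60 °C
Reagents that add atoms: none
Why: Williamson ether synthesis removes the acidic phenol proton, which would otherwise destroy the Grignard reagent made next.

Step 4
Reactants: 8 2-benzyloxy-5-bromo-1,3-dimethoxybenzene
Product: 9 4-benzyloxy-3,5-dimethoxyphenylmagnesium bromide (THF solution, titrated and used directly)
Conditions: Mg turnings, I2 (cat.), THF, 50 °C
Reagents that add atoms: magnesium, [Mg]
Why: Grignard formation by insertion of magnesium into the aryl C–Br bond, to which the benzyl and methyl ethers are inert.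

Step 5
Reactants: 6 (R)-2-(4-benzyloxy-3,5-dimethoxyphenyl)-2,3-dihydro-4H-pyran-4-one; 9 4-benzyloxy-3,5-dimethoxyphenylmagnesium bromide; 10 formaldehyde (anhydrous monomer in THF, from cracked paraformaldehyde)
Product: 12 (2R,3S,6R)-2,6-bis(4-benzyloxy-3,5-dimethoxyphenyl)-3-(hydroxymethyl)tetrahydro-4H-pyran-4-one, via bromomagnesium enolate 11 (not isolated)
Conditions: CuBr·SMe2 (20 mol %), THF, −78 → −40 °C (slow addition of 9); then CH2O (excess), −78 °C; pH 7 buffer
Reagents that add atoms: none
Why: Transmetalation of 9 to copper generates an aryl cuprate that π-complexes the vinylogous ester 6, adds at its β-carbon (C-6 of 6) and releases the bromomagnesium enolate 11, which then attacks monomeric formaldehyde through its α-carbon in an aldol addition. The closest known reaction type is the trans-selective copper-mediated Grignard conjugate addition to 2-substituted 2,3-dihydro-4H-pyran-4-ones with trapping of the regiodefined enolate by an aldehyde. No ring is closed: the step forms the C-5–aryl bond and the C-4–CH2OH bond of the target on the intact six-membered ring. The new aryl-bearing centre is controlled by the existing stereocentre of 6, whose aryl group sits pseudo-equatorial on the half-chair, so that the stereoelectronically required axial attack comes from the opposite face and gives the 2,6-trans diaryl arrangement. The hydroxymethyl-bearing centre is controlled by the newly introduced axial aryl group next to it, formaldehyde approaching the enolate anti to that group, which is also the arrangement favoured at equilibrium. The step needs 1,4- over 1,2-addition, secured by copper catalysis with slow addition of 9 at low temperature, and hydroxymethylation at the enolate carbon only, secured by adding formaldehyde at −78 °C before proton transfer can relocate the enolate and by a neutral quench that avoids dehydration or retro-aldol loss.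

Step 6
Reactants: 12 (2R,3S,6R)-2,6-bis(4-benzyloxy-3,5-dimethoxyphenyl)-3-(hydroxymethyl)tetrahydro-4H-pyran-4-one
Product: 13 (2R,3S,6R)-2,6-bis(4-benzyloxy-3,5-dimethoxyphenyl)-3-[(tert-butyldimethylsilyloxy)methyl]tetrahydro-4H-pyran-4-one
Conditions: t-BuMe2SiCl, imidazole, DMF, 0 °C → rt
Reagents that add atoms: tert-butyldimethylsilyl chloride, CC(C)(C)[Si](C)(C)Cl
Why: Silylation of the primary alcohol under mild amine-base conditions forms no enolate, and it prevents the hydroxyl group from later capturing the ketene as a cis-fused lactone.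

Step 7
Reactants: 13 (2R,3S,6R)-2,6-bis(4-benzyloxy-3,5-dimethoxyphenyl)-3-[(tert-butyldimethylsilyloxy)methyl]tetrahydro-4H-pyran-4-one
Product: 15 (2R,3S,6S)-2,6-bis(4-benzyloxy-3,5-dimethoxyphenyl)-3-[(tert-butyldimethylsilyloxy)methyl]-5-diazotetrahydro-4H-pyran-4-one, via trifluoroacetyl ketone 14 (not isolated)
Conditions: LiN(SiMe3)2, THF, −78 °C; CF3CO2CH2CF3, −78 °C; then MeSO2N3, Et3N, MeCN, rt
Reagents that add atoms: methanesulfonyl azide, CS(=O)(=O)N=[N+]=[N-]
Why: Deacylative (Regitz-type) diazo transfer, in which kinetic deprotonation occurs at the unhindered C-5 methylene and not at the tertiary C-3, Claisen-type trifluoroacetylation activates that carbon, and the sulfonyl azide delivers N2 with loss of the trifluoroacetyl group, leaving the three stereocentres untouched (the C-6 descriptor changes only because the diazo carbon now outranks the aryl group).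

Step 8
Reactants: 15 (2R,3S,6S)-2,6-bis(4-benzyloxy-3,5-dimethoxyphenyl)-3-[(tert-butyldimethylsilyloxy)methyl]-5-diazotetrahydro-4H-pyran-4-one
Product: 18 methyl (2R,3R,4S,5R)-2,5-bis(4-benzyloxy-3,5-dimethoxyphenyl)-4-[(tert-butyldimethylsilyloxy)methyl]tetrahydrofuran-3-carboxylate, via ketene 16 (not isolated), via ester epimer mixture 17 (not isolated)
Conditions: hν (λ > 300 nm, Pyrex), MeOH, 0 °C; then NaOMe (0.3 equiv), MeOH, rt → 40 °C
Reagents that add atoms: methanol, CO
Why: Photochemical Wolff rearrangement of the s-cis-locked cyclic α-diazoketone contracts the ring, the silyloxymethyl-bearing carbon migrating with retention to the diazo carbon; methanol captures the ketene, and methoxide then equilibrates the only acidic centre (C-3) to the isomer with the ester trans to both the C-2 aryl group and the C-4 side chain.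

Step 9
Reactants: 18 methyl (2R,3R,4S,5R)-2,5-bis(4-benzyloxy-3,5-dimethoxyphenyl)-4-[(tert-butyldimethylsilyloxy)methyl]tetrahydrofuran-3-carboxylate
Product: 19 [(2R,3S,4S,5R)-2,5-bis(4-benzyloxy-3,5-dimethoxyphenyl)-4-[(tert-butyldimethylsilyloxy)methyl]tetrahydrofuran-3-yl]methanol
Conditions: LiAlH4, THF, 0 °C
Reagents that add atoms: none
Why: Hydride reduction of the ester to the primary alcohol, which fixes C-3 against further epimerisation while the silyl and benzyl ethers are inert to the reagent at 0 °C.

Step 10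
Reactants: 19 [(2R,3S,4S,5R)-2,5-bis(4-benzyloxy-3,5-dimethoxyphenyl)-4-[(tert-butyldimethylsilyloxy)methyl]tetrahydrofuran-3-yl]methanol
Product: 20 [(2R,3S,4S,5R)-2,5-bis(4-benzyloxy-3,5-dimethoxyphenyl)tetrahydrofuran-3,4-diyl]dimethanol
Conditions: Bu4NF, THF, rt
Reagents that add atoms: none
Why: Fluoride-induced desilylation, driven by the strength of the Si–F bond, frees the second primary alcohol without touching the benzyl ethers or any stereocentre.

Step 11
Reactants: 20 [(2R,3S,4S,5R)-2,5-bis(4-benzyloxy-3,5-dimethoxyphenyl)tetrahydrofuran-3,4-diyl]dimethanol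
Product: 21 [(2R,3S,4S,5R)-2,5-bis(4-hydroxy-3,5-dimethoxyphenyl)tetrahydrofuran-3,4-diyl]dimethanol (CNP0170897.1)
Conditions: H2 (1 atm), Pd/C, EtOAc–MeOH, rt
Reagents that add atoms: none
Why: Catalytic hydrogenolysis cleaves the two aryl benzyl ethers, which under neutral conditions should react much faster than the ring benzylic C–O bonds, so the reaction is stopped once two equivalents of hydrogen are taken up.

**Compound list**

1 | syringaldehyde | COc1cc(C=O)cc(OC)c1O | starting material
2 | benzyl bromide | BrCc1ccccc1 | starting material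
3 | 4-benzyloxy-3,5-dimethoxybenzaldehyde | COc1cc(C=O)cc(OC)c1OCc1ccccc1 | intermediate
4 | (E)-1-methoxy-3-(trimethylsilyloxy)buta-1,3-diene | CO/C=C/C(=C)O[Si](C)(C)C | starting material
5 | (R,E)-5-(4-benzyloxy-3,5-dimethoxyphenyl)-1-methoxy-5-(trimethylsilyloxy)pent-1-en-3-one (silyl aldol adduct, formed in the flask) | CO/C=C/C(=O)C[C@@H](O[Si](C)(C)C)c1cc(OC)c(OCc2ccccc2)c(OC)c1 | intermediate
6 | (R)-2-(4-benzyloxy-3,5-dimethoxyphenyl)-2,3-dihydro-4H-pyran-4-one | COc1cc([C@@H]2OC=CC(=O)C2)cc(OC)c1OCc1ccccc1 | intermediate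
7 | 4-bromo-2,6-dimethoxyphenol | COc1cc(Br)cc(OC)c1O | starting material
8 | 2-benzyloxy-5-bromo-1,3-dimethoxybenzene | COc1cc(Br)cc(OC)c1OCc1ccccc1 | intermediate
9 | 4-benzyloxy-3,5-dimethoxyphenylmagnesium bromide | COc1cc([Mg]Br)cc(OC)c1OCc1ccccc1 | intermediate
10 | formaldehyde | C=O | starting material
11 | bromomagnesium (2R,6R)-2,6-bis(4-benzyloxy-3,5-dimethoxyphenyl)-3,6-dihydro-2H-pyran-4-olate (2,6-trans enolate, formed in the flask) | COc1cc([C@@H]2O[C@@H](c3cc(OC)c(OCc4ccccc4)c(OC)c3)C=C(O[Mg]Br)C2)cc(OC)c1OCc1ccccc1 | intermediate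
12 | (2R,3S,6R)-2,6-bis(4-benzyloxy-3,5-dimethoxyphenyl)-3-(hydroxymethyl)tetrahydro-4H-pyran-4-one (2,6-trans, 2,3-trans) | COc1cc([C@@H]2O[C@@H](c3cc(OC)c(OCc4ccccc4)c(OC)c3)[C@H](CO)C(=O)C2)cc(OC)c1OCc1ccccc1 | intermediate
13 | (2R,3S,6R)-2,6-bis(4-benzyloxy-3,5-dimethoxyphenyl)-3-[(tert-butyldimethylsilyloxy)methyl]tetrahydro-4H-pyran-4-one | COc1cc([C@@H]2O[C@@H](c3cc(OC)c(OCc4ccccc4)c(OC)c3)[C@H](CO[Si](C)(C)C(C)(C)C)C(=O)C2)cc(OC)c1OCc1ccccc1 | intermediate
14 | (2R,3S,6R)-2,6-bis(4-benzyloxy-3,5-dimethoxyphenyl)-3-[(tert-butyldimethylsilyloxy)methyl]-5-(trifluoroacetyl)tetrahydro-4H-pyran-4-one (C-5 unassigned, largely enolised, formed in the flask) | COc1cc([C@@H]2O[C@@H](c3cc(OC)c(OCc4ccccc4)c(OC)c3)[C@H](CO[Si](C)(C)C(C)(C)C)C(=O)C2C(=O)C(F)(F)F)cc(OC)c1OCc1ccccc1 | intermediate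
15 | (2R,3S,6S)-2,6-bis(4-benzyloxy-3,5-dimethoxyphenyl)-3-[(tert-butyldimethylsilyloxy)methyl]-5-diazotetrahydro-4H-pyran-4-one | COc1cc([C@@H]2O[C@@H](c3cc(OC)c(OCc4ccccc4)c(OC)c3)[C@H](CO[Si](C)(C)C(C)(C)C)C(=O)C2=[N+]=[N-])cc(OC)c1OCc1ccccc1 | intermediate
16 | 2,5-bis(4-benzyloxy-3,5-dimethoxyphenyl)-4-[(tert-butyldimethylsilyloxy)methyl]-3-(oxomethylidene)tetrahydrofuran (ketene, ring stereocentres as in 15, formed in the flask) | COc1cc([C@@H]2O[C@@H](c3cc(OC)c(OCc4ccccc4)c(OC)c3)[C@H](CO[Si](C)(C)C(C)(C)C)C2=C=O)cc(OC)c1OCc1ccccc1 | intermediate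
17 | methyl (2R,4S,5R)-2,5-bis(4-benzyloxy-3,5-dimethoxyphenyl)-4-[(tert-butyldimethylsilyloxy)methyl]tetrahydrofuran-3-carboxylate (mixture of C-3 epimers, formed in the flask) | COc1cc([C@@H]2O[C@@H](c3cc(OC)c(OCc4ccccc4)c(OC)c3)[C@H](CO[Si](C)(C)C(C)(C)C)C2C(=O)OC)cc(OC)c1OCc1ccccc1 | intermediate
18 | methyl (2R,3R,4S,5R)-2,5-bis(4-benzyloxy-3,5-dimethoxyphenyl)-4-[(tert-butyldimethylsilyloxy)methyl]tetrahydrofuran-3-carboxylate (all-trans) | COc1cc([C@@H]2O[C@@H](c3cc(OC)c(OCc4ccccc4)c(OC)c3)[C@H](CO[Si](C)(C)C(C)(C)C)[C@H]2C(=O)OC)cc(OC)c1OCc1ccccc1 | intermediate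
19 | [(2R,3S,4S,5R)-2,5-bis(4-benzyloxy-3,5-dimethoxyphenyl)-4-[(tert-butyldimethylsilyloxy)methyl]tetrahydrofuran-3-yl]methanol | COc1cc([C@@H]2O[C@@H](c3cc(OC)c(OCc4ccccc4)c(OC)c3)[C@H](CO[Si](C)(C)C(C)(C)C)[C@H]2CO)cc(OC)c1OCc1ccccc1 | intermediate
20 | [(2R,3S,4S,5R)-2,5-bis(4-benzyloxy-3,5-dimethoxyphenyl)tetrahydrofuran-3,4-diyl]dimethanol | COc1cc([C@@H]2O[C@@H](c3cc(OC)c(OCc4ccccc4)c(OC)c3)[C@H](CO)[C@H]2CO)cc(OC)c1OCc1ccccc1 | intermediate
21 | [(2R,3S,4S,5R)-2,5-bis(4-hydroxy-3,5-dimethoxyphenyl)tetrahydrofuran-3,4-diyl]dimethanol (CNP0170897.1) | COc1cc([C@@H]2O[C@@H](c3cc(OC)c(O)c(OC)c3)[C@H](CO)[C@H]2CO)cc(OC)c1O | target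

**Step count**

Total: 11 steps. Longest linear sequence: 9 steps (steps 1, 2, 5–11; the branch through steps 3 and 4 is equally long).

**Steps most likely to fail**

Step 5 (key step). The magnesium enolate may be lost to proton transfer or to β-elimination of the ring oxygen before formaldehyde reaches it. Formaldehyde may oligomerise or add a second time, the aldol may dehydrate on work-up, and 1,2-addition of the Grignard reagent competes if copper turnover is slow. The fallback sets out from 6 and 9 and returns at 12, making the same two bonds in two separate operations. Conjugate addition of 9 with CuBr·SMe2 (cat.) and Me3SiCl in THF at −78 °C, where the silyl chloride accelerates the 1,4-addition and captures the enolate, should give after an Et3N quench the isolable silyl enol ether (2R,6R)-2,6-bis(4-benzyloxy-3,5-dimethoxyphenyl)-4-(trimethylsilyloxy)-3,6-dihydro-2H-pyran F1. A Lewis-acid-catalysed Mukaiyama aldol hydroxymethylation of F1 with aqueous formaldehyde and Sc(OTf)3 (cat.) in THF–H2O at rt should then deliver 12, the electrophile again approaching anti to the neighbouring aryl group.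

Step 7. Enolisation may occur toward C-3 and be followed by β-elimination of the silyloxy group. The C-5 enolate may open the ring by β-elimination of the ring oxygen, which would erode the 2,6-trans relationship on reclosure. C-acylation may also be incomplete. The fallback sets out from 13 and returns at 15 without forming any metal enolate. Heating 13 with tert-butoxybis(dimethylamino)methane in toluene at 60 °C should condense at the only ring methylene to give the enaminone 2,6-bis(4-benzyloxy-3,5-dimethoxyphenyl)-3-[(tert-butyldimethylsilyloxy)methyl]-5-[(dimethylamino)methylidene]tetrahydro-4H-pyran-4-one F2 (ring stereocentres as in 13, E geometry expected). Diazo transfer onto the enaminone with p-toluenesulfonyl azide in MeCN at rt, by triazoline formation and cycloreversion, should release the sulfonyl formamidine and give 15.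

Step 8. The ketene–methanol adduct is protonated on the open face, which places the ester cis to both neighbours. Equilibration of this hindered ester with methoxide may then be slow, or may be accompanied by opening of the ring through β-elimination of the ring oxygen. The fallback sets out from 17 (isolated by omitting the methoxide stage) and returns at 19, moving the equilibration to the more acidic aldehyde oxidation level. Reduction with iBu2AlH in CH2Cl2 at −78 °C should give the aldehyde (2R,4S,5R)-2,5-bis(4-benzyloxy-3,5-dimethoxyphenyl)-4-[(tert-butyldimethylsilyloxy)methyl]tetrahydrofuran-3-carbaldehyde F3 as a mixture of C-3 epimers. Treatment with DBU in CH2Cl2 at rt should equilibrate it to the all-trans aldehyde (2R,3R,4S,5R)-2,5-bis(4-benzyloxy-3,5-dimethoxyphenyl)-4-[(tert-butyldimethylsilyloxy)methyl]tetrahydrofuran-3-carbaldehyde F4. Reduction with NaBH4 in MeOH at 0 °C should then give 19.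

**Further compounds**

F1 | step 5 | (2R,6R)-2,6-bis(4-benzyloxy-3,5-dimethoxyphenyl)-4-(trimethylsilyloxy)-3,6-dihydro-2H-pyran | COc1cc([C@@H]2O[C@@H](c3cc(OC)c(OCc4ccccc4)c(OC)c3)C=C(O[Si](C)(C)C)C2)cc(OC)c1OCc1ccccc1
F2 | step 7 | 2,6-bis(4-benzyloxy-3,5-dimethoxyphenyl)-3-[(tert-butyldimethylsilyloxy)methyl]-5-[(dimethylamino)methylidene]tetrahydro-4H-pyran-4-one (ring stereocentres as in 13) | COc1cc([C@@H]2O[C@@H](c3cc(OC)c(OCc4ccccc4)c(OC)c3)[C@H](CO[Si](C)(C)C(C)(C)C)C(=O)/C2=C/N(C)C)cc(OC)c1OCc1ccccc1
F3 | step 8 | (2R,4S,5R)-2,5-bis(4-benzyloxy-3,5-dimethoxyphenyl)-4-[(tert-butyldimethylsilyloxy)methyl]tetrahydrofuran-3-carbaldehyde (mixture of C-3 epimers) | COc1cc([C@@H]2O[C@@H](c3cc(OC)c(OCc4ccccc4)c(OC)c3)[C@H](CO[Si](C)(C)C(C)(C)C)C2C=O)cc(OC)c1OCc1ccccc1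
F4 | step 8 | (2R,3R,4S,5R)-2,5-bis(4-benzyloxy-3,5-dimethoxyphenyl)-4-[(tert-butyldimethylsilyloxy)methyl]tetrahydrofuran-3-carbaldehyde | COc1cc([C@@H]2O[C@@H](c3cc(OC)c(OCc4ccccc4)c(OC)c3)[C@H](CO[Si](C)(C)C(C)(C)C)[C@H]2C=O)cc(OC)c1OCc1ccccc1
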